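**Retrosynthetic overview**
- Numbering used throughout: C1 lactone C=O, C2=C3, C4 ring CH2, C5 lactone O–CH, C6 free carbinol, C7 and C10 oxolane O–CH, C11 caffeate carbinol, C12 methyl. Last disconnections are the caffeate ester at O11 and three silyl ethers.
- Key disconnection C3–C4. In the dihydropyranone ring the enoate β-carbon C3 is bonded to a CH2 (C4) that sits next to the ring-oxygen carbon C5. C1–C3 is therefore an acrylate on O5, and C4–C5–O5 is a terminal epoxide opened by iodide. The ring closes when a carbene umpoles the acrylate β-carbon and C3 displaces iodide at C4.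
- The C4–C5 oxirane (a temporary ring) comes from a matched Sharpless epoxidation of the C6 allylic alcohol; C6 comes from chelation-controlled vinyl addition to the oxolane-2-carbaldehyde.
- The oxolane comes from two chiral-pool pieces: (R)-benzyl glycidyl ether (C6–C8) and the acetylide of (S)-but-3-yn-2-ol (C9–C12). O7 closes onto C10 (5-endo-dig), then cis hydrogenation sets C10.
- Ring order: oxolane (step 3), oxirane (step 6, opened in step 8), dihydropyranone (step 10).

Key step: step 10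

Remark: the target SMILES is read as 5R,6S,7R,10S,11S, i.e. a 2,5-cis oxolane with C5/C6 erythro and C6/C7 threo.

**Route**

Step 1
Reactants: 1 (S)-but-3-yn-2-ol
Product: 2 (S)-(but-3-yn-2-yloxy)triethylsilane
Conditions: TESCl, imidazole, CH2Cl2, 0 °C → rt
Reagents that add atoms: chlorotriethylsilane, CC[Si](Cl)(CC)CC
Why: Silylation of the secondary alcohol with a chlorosilane and imidazole; the C11 stereocentre is carried over unchanged from the chiral-pool alcohol.

Step 2
Reactants: 2 (S)-(but-3-yn-2-yloxy)triethylsilane; 3 (R)-2-[(benzyloxy)methyl]oxirane (benzyl (R)-glycidyl ether)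
Product: 4 (2R,6S)-1-(benzyloxy)-6-[(triethylsilyl)oxy]hept-4-yn-2-ol
Conditions: 2, n-BuLi, THF, −78 °C; BF3·OEt2; then 3, −78 °C; aqueous work-up
Reagents that add atoms: none
Why: The alkynyl trifluoroborate formed in situ should open the terminal epoxide at its CH2 carbon (Yamaguchi–Hirao alkynylation), joining C8–C9 while C7 keeps the glycidyl configuration because its C–O bond is not touched.

Step 3
Reactants: 4 (2R,6S)-1-(benzyloxy)-6-[(triethylsilyl)oxy]hept-4-yn-2-ol
Product: 7 {(2R,5S)-5-[(1S)-1-[(triethylsilyl)oxy]ethyl]oxolan-2-yl}methanol, via dihydrofuran 5 (not isolated), via benzyl ether 6 (not isolated)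
Conditions: Ph3PAuCl (2 mol %), AgOTf (2 mol %), CH2Cl2, rt; filter through basic Al2O3; H2 (1 atm), 5% Rh/Al2O3, EtOAc; then H2, Pd(OH)2/C, EtOAc
Reagents that add atoms: none
Why: Gold-catalysed 5-endo-dig hydroalkoxylation of the homopropargylic alcohol (O7 onto C10) should give the cyclic enol ether; heterogeneous hydrogenation then adds H2 to C9=C10 from the face opposite the C7 substituent, setting C10 (S) and the 2,5-cis oxolane, and hydrogenolysis frees the primary alcohol.

Step 4
Reactants: 7 {(2R,5S)-5-[(1S)-1-[(triethylsilyl)oxy]ethyl]oxolan-2-yl}methanol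
Product: 8 (2R,5S)-5-[(1S)-1-[(triethylsilyl)oxy]ethyl]oxolane-2-carbaldehyde
Conditions: TEMPO (cat.), PhI(OAc)2, CH2Cl2, rt
Reagents that add atoms: none
Why: Nitroxyl/hypervalent-iodine oxidation of the primary alcohol stops at the aldehyde under near-neutral conditions, so the silyl ether and the α-alkoxy centre C7 should not be endangered.

Step 5
Reactants: 8 (2R,5S)-5-[(1S)-1-[(triethylsilyl)oxy]ethyl]oxolane-2-carbaldehyde
Product: 9 (1R)-1-{(2R,5S)-5-[(1S)-1-[(triethylsilyl)oxy]ethyl]oxolan-2-yl}prop-2-en-1-ol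
Conditions: MgBr2·OEt2, CH2Cl2, −78 °C; then CH2=CHMgBr (THF solution), −78 °C; NH4Cl (aq)
Reagents that add atoms: vinylmagnesium bromide, C=C[Mg]Br
Why: Chelation-controlled (Cram-chelate) Grignard addition: magnesium bridges the aldehyde oxygen and ring oxygen O7, the vinyl group attacks the face away from C8, and C6 is set threo to C7.

Step 6
Reactants: 9 (1R)-1-{(2R,5S)-5-[(1S)-1-[(triethylsilyl)oxy]ethyl]oxolan-2-yl}prop-2-en-1-ol
Product: 10 (S)-[(2R)-oxiran-2-yl]{(2R,5S)-5-[(1S)-1-[(triethylsilyl)oxy]ethyl]oxolan-2-yl}methanol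
Conditions: Ti(OiPr)4 (cat.), L-(+)-diisopropyl tartrate, t-BuOOH, 4 Å MS, CH2Cl2, −20 °C
Reagents that add atoms: tert-butyl hydroperoxide, CC(C)(C)OO
Why: Sharpless asymmetric epoxidation of the secondary allylic alcohol in the matched sense: with L-(+)-tartrate this C6 epimer is the fast-reacting one and should give the erythro epoxy alcohol, setting C5 (R), while any C6 epimer from step 5 reacts slowly and is left behind.

Step 7
Reactants: 10 (S)-[(2R)-oxiran-2-yl]{(2R,5S)-5-[(1S)-1-[(triethylsilyl)oxy]ethyl]oxolan-2-yl}methanol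
Product: 11 tert-butyldimethyl{(S)-[(2R)-oxiran-2-yl][(2R,5S)-5-[(1S)-1-[(triethylsilyl)oxy]ethyl]oxolan-2-yl]methoxy}silane
Conditions: TBSOTf, 2,6-lutidine, CH2Cl2, −78 °C
Reagents that add atoms: tert-butyldimethylsilyl trifluoromethanesulfonate, CC(C)(C)[Si](C)(C)OS(=O)(=O)C(F)(F)F
Why: Silyl triflate silylation of the hindered C6 alcohol at low temperature with a hindered base should leave the epoxide and the TES ether intact; this TBS ether keeps O6 distinct from O5 and O11 until the end.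

Step 8
Reactants: 11 tert-butyldimethyl{(S)-[(2R)-oxiran-2-yl][(2R,5S)-5-[(1S)-1-[(triethylsilyl)oxy]ethyl]oxolan-2-yl]methoxy}silane
Product: 12 (2S,3R)-3-[(tert-butyldimethylsilyl)oxy]-1-iodo-3-{(2R,5S)-5-[(1S)-1-[(triethylsilyl)oxy]ethyl]oxolan-2-yl}propan-2-ol
Conditions: LiI, AcOH, THF, 0 °C → rt
Reagents that add atoms: lithium iodide, [Li+].[I-]
Why: Iodide opens the acid-activated terminal epoxide by SN2 at the CH2 carbon C4 (halohydrin formation), so the C5–O bond is untouched and C5 keeps its configuration (the descriptors change only through CIP priorities).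

Step 9
Reactants: 12 (2S,3R)-3-[(tert-butyldimethylsilyl)oxy]-1-iodo-3-{(2R,5S)-5-[(1S)-1-[(triethylsilyl)oxy]ethyl]oxolan-2-yl}propan-2-ol
Product: 13 (2S,3S)-3-[(tert-butyldimethylsilyl)oxy]-1-iodo-3-{(2R,5S)-5-[(1S)-1-[(triethylsilyl)oxy]ethyl]oxolan-2-yl}propan-2-yl prop-2-enoate
Conditions: acryloyl chloride, iPr2NEt, DMAP (cat.), CH2Cl2, −40 → 0 °C
Reagents that add atoms: acryloyl chloride, C=CC(=O)Cl
Why: O-Acylation of the secondary alcohol with an acid chloride and a hindered amine at low temperature should be faster than base-induced re-closure of the iodohydrin; it installs C1–C3 on O5.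

Step 10
Reactants: 13 (2S,3S)-3-[(tert-butyldimethylsilyl)oxy]-1-iodo-3-{(2R,5S)-5-[(1S)-1-[(triethylsilyl)oxy]ethyl]oxolan-2-yl}propan-2-yl prop-2-enoate
Product: 14 (6R)-6-{(S)-[(tert-butyldimethylsilyl)oxy][(2R,5S)-5-[(1S)-1-[(triethylsilyl)oxy]ethyl]oxolan-2-yl]methyl}-5,6-dihydro-2H-pyran-2-one
Conditions: 1,3,4-triphenyl-1,2,4-triazolium tetrafluoroborate (15 mol %), K3PO4 (2.5 equiv), 1,2-dimethoxyethane, 80 °C, slow addition of 13 (final 0.01 M)
Reagents that add atoms: none
Why: Proposed new method: the triazolylidene adds to the acrylate β-carbon C3, a proton shift from C3 to C2 gives the deoxy-Breslow (ene-1,1-diamine) intermediate in which C3 is nucleophilic, C3 displaces iodide from the primary C4 in an intramolecular SN2 step, and E1cB loss of the azolium from C3 (deprotonation at C2 by phosphate) releases the carbene and the C2=C3 double bond. The closest known reaction type is the carbene-catalysed intramolecular β-alkylation of α,β-unsaturated esters that carry a pendant alkyl halide or sulfonate (umpolung of a Michael acceptor), supported by the carbene-catalysed tail-to-tail dimerisation of methacrylates through isolable deoxy-Breslow intermediates; new here is the tether through the ester oxygen, which turns the cyclisation into a lactone synthesis by C–C bond formation. One ring is closed, the six-membered lactone, in 6-exo-tet mode at C4 (the C–I bond lies outside the forming ring) from the s-cis ester rotamer, which the long-lived ionic intermediates can reach. No stereocentre is formed: only the CH2–I bond next to C5 is broken, so C5 (R) and the four other centres are retained. The step needs alkylation at C3 and not at C2 (which would give an α-methylene γ-lactone) and cyclisation in preference to intermolecular Michael oligomerisation; the first is secured by the deoxy-Breslow resting state that localises nucleophilicity on C3, the second by slow addition at high dilution and by 13 having no free hydroxyl and no second electrophilic alkene.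

Step 11
Reactants: 14 (6R)-6-{(S)-[(tert-butyldimethylsilyl)oxy][(2R,5S)-5-[(1S)-1-[(triethylsilyl)oxy]ethyl]oxolan-2-yl]methyl}-5,6-dihydro-2H-pyran-2-one
Product: 15 (6R)-6-{(S)-[(tert-butyldimethylsilyl)oxy][(2R,5S)-5-[(1S)-1-hydroxyethyl]oxolan-2-yl]methyl}-5,6-dihydro-2H-pyran-2-one
Conditions: PPTS (cat.), MeOH/CH2Cl2, 0 °C
Reagents that add atoms: none
Why: Acid-catalysed methanolysis should remove the unhindered secondary TES ether much faster than the hindered TBS ether between the two rings, and the lactone is inert to these conditions.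

Step 12
Reactants: 16 caffeic acid, (2E)-3-(3,4-dihydroxyphenyl)prop-2-enoic acid
Product: 18 (2E)-3-{3,4-bis[(tert-butyldimethylsilyl)oxy]phenyl}prop-2-enoic acid, via silyl ester 17 (not isolated)
Conditions: TBSCl (3.3 equiv), imidazole, DMF, rt; then AcOH/THF/H2O (3:1:1), rt
Reagents that add atoms: tert-butyldimethylsilyl chloride, CC(C)(C)[Si](C)(C)Cl
Why: Exhaustive silylation followed by selective hydrolysis of the labile silyl ester should leave the two acid-stable aryl TBS ethers and the free acid.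

Step 13
Reactants: 15 (6R)-6-{(S)-[(tert-butyldimethylsilyl)oxy][(2R,5S)-5-[(1S)-1-hydroxyethyl]oxolan-2-yl]methyl}-5,6-dihydro-2H-pyran-2-one; 18 (2E)-3-{3,4-bis[(tert-butyldimethylsilyl)oxy]phenyl}prop-2-enoic acid
Product: 19 (1S)-1-[(2S,5R)-5-{(S)-[(tert-butyldimethylsilyl)oxy][(2R)-6-oxo-3,6-dihydro-2H-pyran-2-yl]methyl}oxolan-2-yl]ethyl (2E)-3-{3,4-bis[(tert-butyldimethylsilyl)oxy]phenyl}prop-2-enoate
Conditions: EDC·HCl, DMAP, CH2Cl2, 0 °C → rt
Reagents that add atoms: none
Why: Steglich esterification of the only free hydroxyl (O11); no stereocentre is involved and the C11–O bond is not broken.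

Step 14
Reactants: 19 (1S)-1-[(2S,5R)-5-{(S)-[(tert-butyldimethylsilyl)oxy][(2R)-6-oxo-3,6-dihydro-2H-pyran-2-yl]methyl}oxolan-2-yl]ethyl (2E)-3-{3,4-bis[(tert-butyldimethylsilyl)oxy]phenyl}prop-2-enoate
Product: 20 (1S)-1-[(2S,5R)-5-{(S)-hydroxy[(2R)-6-oxo-3,6-dihydro-2H-pyran-2-yl]methyl}oxolan-2-yl]ethyl (2E)-3-(3,4-dihydroxyphenyl)prop-2-enoate (CNP0300981.1)
Conditions: HF·pyridine, pyridine/THF, 0 °C → rt
Reagents that add atoms: none
Why: Fluoride-driven Si–O cleavage under buffered, weakly acidic conditions should remove all three TBS groups without touching the enoate lactone, the caffeate ester or the oxolane.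

**Compound list**
1 | (S)-but-3-yn-2-ol | C[C@H](O)C#C | starting material
2 | (S)-(but-3-yn-2-yloxy)triethylsilane | C[C@H](O[Si](CC)(CC)CC)C#C | intermediate
3 | (R)-2-[(benzyloxy)methyl]oxirane | c1ccccc1COC[C@H]1CO1 | starting material
4 | (2R,6S)-1-(benzyloxy)-6-[(triethylsilyl)oxy]hept-4-yn-2-ol | C[C@H](O[Si](CC)(CC)CC)C#CC[C@@H](O)COCc1ccccc1 | intermediate
5 | triethyl{(1S)-1-[(5R)-5-[(benzyloxy)methyl]-4,5-dihydrofuran-2-yl]ethoxy}silane | C[C@H](O[Si](CC)(CC)CC)C1=CC[C@@H](O1)COCc1ccccc1 | intermediate (not isolated)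
6 | triethyl{(1S)-1-[(2S,5R)-5-[(benzyloxy)methyl]oxolan-2-yl]ethoxy}silane | C[C@H](O[Si](CC)(CC)CC)[C@@H]1CC[C@H](COCc2ccccc2)O1 | intermediate (not isolated)
7 | {(2R,5S)-5-[(1S)-1-[(triethylsilyl)oxy]ethyl]oxolan-2-yl}methanol | C[C@H](O[Si](CC)(CC)CC)[C@@H]1CC[C@H](CO)O1 | intermediate
8 | (2R,5S)-5-[(1S)-1-[(triethylsilyl)oxy]ethyl]oxolane-2-carbaldehyde | C[C@H](O[Si](CC)(CC)CC)[C@@H]1CC[C@H](C=O)O1 | intermediate
9 | (1R)-1-{(2R,5S)-5-[(1S)-1-[(triethylsilyl)oxy]ethyl]oxolan-2-yl}prop-2-en-1-ol | C[C@H](O[Si](CC)(CC)CC)[C@@H]1CC[C@H]([C@H](O)C=C)O1 | intermediate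
10 | (S)-[(2R)-oxiran-2-yl]{(2R,5S)-5-[(1S)-1-[(triethylsilyl)oxy]ethyl]oxolan-2-yl}methanol | C[C@H](O[Si](CC)(CC)CC)[C@@H]1CC[C@H]([C@H](O)[C@H]2CO2)O1 | intermediate
11 | tert-butyldimethyl{(S)-[(2R)-oxiran-2-yl][(2R,5S)-5-[(1S)-1-[(triethylsilyl)oxy]ethyl]oxolan-2-yl]methoxy}silane | C[C@H](O[Si](CC)(CC)CC)[C@@H]1CC[C@H]([C@H](O[Si](C)(C)C(C)(C)C)[C@H]2CO2)O1 | intermediate
12 | (2S,3R)-3-[(tert-butyldimethylsilyl)oxy]-1-iodo-3-{(2R,5S)-5-[(1S)-1-[(triethylsilyl)oxy]ethyl]oxolan-2-yl}propan-2-ol | C[C@H](O[Si](CC)(CC)CC)[C@@H]1CC[C@H]([C@H](O[Si](C)(C)C(C)(C)C)[C@H](O)CI)O1 | intermediate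
13 | (2S,3S)-3-[(tert-butyldimethylsilyl)oxy]-1-iodo-3-{(2R,5S)-5-[(1S)-1-[(triethylsilyl)oxy]ethyl]oxolan-2-yl}propan-2-yl prop-2-enoate | C[C@H](O[Si](CC)(CC)CC)[C@@H]1CC[C@H]([C@H](O[Si](C)(C)C(C)(C)C)[C@H](OC(=O)C=C)CI)O1 | intermediate
14 | (6R)-6-{(S)-[(tert-butyldimethylsilyl)oxy][(2R,5S)-5-[(1S)-1-[(triethylsilyl)oxy]ethyl]oxolan-2-yl]methyl}-5,6-dihydro-2H-pyran-2-one | C[C@H](O[Si](CC)(CC)CC)[C@@H]1CC[C@H]([C@H](O[Si](C)(C)C(C)(C)C)[C@H]2CC=CC(=O)O2)O1 | intermediate
15 | (6R)-6-{(S)-[(tert-butyldimethylsilyl)oxy][(2R,5S)-5-[(1S)-1-hydroxyethyl]oxolan-2-yl]methyl}-5,6-dihydro-2H-pyran-2-one | C[C@H](O)[C@@H]1CC[C@H]([C@H](O[Si](C)(C)C(C)(C)C)[C@H]2CC=CC(=O)O2)O1 | intermediate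
16 | caffeic acid, (2E)-3-(3,4-dihydroxyphenyl)prop-2-enoic acid | OC(=O)/C=C/c1ccc(O)c(O)c1 | starting material
17 | tert-butyldimethylsilyl (2E)-3-{3,4-bis[(tert-butyldimethylsilyl)oxy]phenyl}prop-2-enoate | CC(C)(C)[Si](C)(C)OC(=O)/C=C/c1ccc(O[Si](C)(C)C(C)(C)C)c(O[Si](C)(C)C(C)(C)C)c1 | intermediate (not isolated)
18 | (2E)-3-{3,4-bis[(tert-butyldimethylsilyl)oxy]phenyl}prop-2-enoic acid | OC(=O)/C=C/c1ccc(O[Si](C)(C)C(C)(C)C)c(O[Si](C)(C)C(C)(C)C)c1 | intermediate
19 | (1S)-1-[(2S,5R)-5-{(S)-[(tert-butyldimethylsilyl)oxy][(2R)-6-oxo-3,6-dihydro-2H-pyran-2-yl]methyl}oxolan-2-yl]ethyl (2E)-3-{3,4-bis[(tert-butyldimethylsilyl)oxy]phenyl}prop-2-enoate | C[C@H](OC(=O)/C=C/c1ccc(O[Si](C)(C)C(C)(C)C)c(O[Si](C)(C)C(C)(C)C)c1)[C@@H]1CC[C@H]([C@H](O[Si](C)(C)C(C)(C)C)[C@H]2CC=CC(=O)O2)O1 | intermediate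
20 | (1S)-1-[(2S,5R)-5-{(S)-hydroxy[(2R)-6-oxo-3,6-dihydro-2H-pyran-2-yl]methyl}oxolan-2-yl]ethyl (2E)-3-(3,4-dihydroxyphenyl)prop-2-enoate | C[C@H](OC(=O)/C=C/c1ccc(O)c(O)c1)[C@@H]1CC[C@H]([C@H](O)[C@H]2CC=CC(=O)O2)O1 | target

**Step count and risks**

Total step count: 14. Longest linear sequence: 13 steps (steps 1–11, 13 and 14, counted from 1).

Steps most likely to fail:

1. Step 10 (proposed new method). The carbene–acrylate adduct may add to a second acrylate faster than it cyclises (oligomerisation), the enolate form may close at C2 to a five-membered α-methylene lactone, or displacement at the β-branched CH2–I may be too slow before the catalyst is alkylated. The fallback uses known chemistry and sets out from epoxide 11. Dimethylsulfonium methylide (Me3S+ I−, n-BuLi, THF, −10 °C) should convert the terminal epoxide into the one-carbon-longer allylic alcohol (1R,2R)-1-[(tert-butyldimethylsilyl)oxy]-1-{(2R,5S)-5-[(1S)-1-[(triethylsilyl)oxy]ethyl]oxolan-2-yl}but-3-en-2-ol F1. Steglich esterification with but-3-enoic acid (DCC, DMAP cat., CH2Cl2, 0 °C) should give the but-3-enoate F2. Ring-closing metathesis with the second-generation Grubbs catalyst RuCl2(H2IMes)(PCy3)(=CHPh) in CH2Cl2 at 40 °C joins the same two carbons C3 and C4, first as a double bond, and should give the 3,6-dihydro-2H-pyran-2-one F3. Catalytic DBU (CH2Cl2, rt) then moves the double bond into conjugation, and the route is rejoined at lactone 14.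

2. Step 3. The acid-labile cyclic enol ether may hydrolyse or add a second alcohol before it is reduced, and hydrogen may add to both faces of C9=C10. The fallback sets out from alkynol 4. The same gold catalyst in methanol (cycloisomerisation with hydroalkoxylation) should give the stable mixed ketal triethyl{(1S)-1-[(5R)-5-[(benzyloxy)methyl]-2-methoxyoxolan-2-yl]ethoxy}silane F4. Ionic hydrogenation (Et3SiH, BF3·OEt2, CH2Cl2, −78 °C) reduces the derived oxocarbenium ion with hydride entering anti to the C7 substituent, giving the 2,5-cis benzyl ether 6, which is isolated here. Hydrogenolysis (H2, Pd(OH)2/C, EtOAc) returns to the route at alcohol 7.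

3. Step 8 (and the acylation that follows). The triethylsilyl ether may be lost under the acidic iodide opening, and the iodohydrin may re-close to the epoxide under the basic acylation of step 9. The fallback sets out from epoxide 11. Acryloyl chloride with catalytic Bu4NCl (CH2Cl2, rt) opens the epoxide directly, with chloride at the CH2 carbon and the acyl group on O5, giving the chloro ester (2S,3S)-3-[(tert-butyldimethylsilyl)oxy]-1-chloro-3-{(2R,5S)-5-[(1S)-1-[(triethylsilyl)oxy]ethyl]oxolan-2-yl}propan-2-yl prop-2-enoate F5 under neutral conditions. Finkelstein exchange (NaI, butan-2-one, reflux) returns to the route at iodo acrylate 13.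

Further compounds
F1 | step 10 | (1R,2R)-1-[(tert-butyldimethylsilyl)oxy]-1-{(2R,5S)-5-[(1S)-1-[(triethylsilyl)oxy]ethyl]oxolan-2-yl}but-3-en-2-ol | C[C@H](O[Si](CC)(CC)CC)[C@@H]1CC[C@H]([C@H](O[Si](C)(C)C(C)(C)C)[C@H](O)C=C)O1
F2 | step 10 | (1S,2R)-1-[(tert-butyldimethylsilyl)oxy]-1-{(2R,5S)-5-[(1S)-1-[(triethylsilyl)oxy]ethyl]oxolan-2-yl}but-3-en-2-yl but-3-enoate | C[C@H](O[Si](CC)(CC)CC)[C@@H]1CC[C@H]([C@H](O[Si](C)(C)C(C)(C)C)[C@H](OC(=O)CC=C)C=C)O1
F3 | step 10 | (6R)-6-{(S)-[(tert-butyldimethylsilyl)oxy][(2R,5S)-5-[(1S)-1-[(triethylsilyl)oxy]ethyl]oxolan-2-yl]methyl}-3,6-dihydro-2H-pyran-2-one | C[C@H](O[Si](CC)(CC)CC)[C@@H]1CC[C@H]([C@H](O[Si](C)(C)C(C)(C)C)[C@H]2C=CCC(=O)O2)O1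
F4 | step 3 | triethyl{(1S)-1-[(5R)-5-[(benzyloxy)methyl]-2-methoxyoxolan-2-yl]ethoxy}silane (both ketal epimers) | C[C@H](O[Si](CC)(CC)CC)C1(OC)CC[C@H](COCc2ccccc2)O1
F5 | step 8 | (2S,3S)-3-[(tert-butyldimethylsilyl)oxy]-1-chloro-3-{(2R,5S)-5-[(1S)-1-[(triethylsilyl)oxy]ethyl]oxolan-2-yl}propan-2-yl prop-2-enoate | C[C@H](O[Si](CC)(CC)CC)[C@@H]1CC[C@H]([C@H](O[Si](C)(C)C(C)(C)C)[C@H](OC(=O)C=C)CCl)O1
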